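**Retrosynthetic overview**
1. Target 13 ⇐ flavone 11 (4'-O-benzyl, 5-O-methyl) by one BCl3 operation that removes the benzyl group and the carbonyl-chelated 5-O-methyl group.
2. Key disconnection: the C2–C1' bond. Instead of the usual chalcone/Algar–Flynn–Oyamada or Baker–Venkataraman assembly, ring B (aryl bromide 9) is attached last to an intact 3-methoxychromone 7 by C2–H zincation and Negishi coupling.
3. Chromone 7 ⇐ ω-methoxy-2-hydroxyacetophenone 5 plus one carbon (DMF-DMA); 5 ⇐ 1,2,3,5-tetramethoxybenzene 1 by ortho-lithiation/Weinreb acylation and chelation-controlled mono-demethylation.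
4. Ring order: ring A is bought, ring C is closed onto it (step 3), ring B is bought and joined in step 5.

Assumption: the target has no stereocentre and no stereogenic double bond (it is achiral), so "single enantiomer" sets no stereochemical task.

**Step 1**
Reactants: 1 1,2,3,5-tetramethoxybenzene; 2 N,2-dimethoxy-N-methylacetamide
Product: 4 2-methoxy-1-(2,3,4,6-tetramethoxyphenyl)ethan-1-one, via aryllithium 3 (not isolated)
Conditions: n-BuLi (1.1 equiv), THF, 0 °C → rt, 1 h; then 2 (1.2 equiv), –78 → 0 °C; 1 M HCl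
Reagents that add atoms: none
Why: Directed ortho-metalation removes the ring hydrogen flanked by two methoxy groups (C4 and C6 are equivalent by symmetry, so one aryllithium forms), and the Weinreb ketone synthesis stops at the chelated tetrahedral adduct so only the ketone is released on work-up; this also avoids an acid chloride/AlCl3 acylation, where a methoxyacetyl cation would lose CO.

**Step 2**
Reactants: 4 2-methoxy-1-(2,3,4,6-tetramethoxyphenyl)ethan-1-one
Product: 5 1-(2-hydroxy-3,4,6-trimethoxyphenyl)-2-methoxyethan-1-one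
Conditions: BCl3 (1.2 equiv), CH2Cl2, –78 → 0 °C; then H2O
Reagents that add atoms: none
Why: Chelation-controlled Lewis-acid demethylation: boron bound to the ketone cleaves an ortho methoxy group, and of the two the one flanked by the 3-OMe (twisted out of plane, most basic, strain-relieving) goes first, as in the classical selective demethylation of 2,3,4,6-tetramethoxyacetophenones.

**Step 3**
Reactants: 5 1-(2-hydroxy-3,4,6-trimethoxyphenyl)-2-methoxyethan-1-one
Product: 7 3,5,7,8-tetramethoxy-4H-chromen-4-one, via enaminone 6 (not isolated)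
Conditions: DMF-DMA (3 equiv), toluene, 100 °C; then AcOH, 90 °C
Reagents that add atoms: N,N-dimethylformamide dimethyl acetal, COC(OC)N(C)C
Why: Enaminone chromone synthesis: the activated α-methylene condenses with the amide acetal, and the only free phenol closes ring C by oxa-Michael addition–elimination of dimethylamine, giving the 5,7,8-pattern unambiguously and leaving C2–H free.

**Step 4**
Reactants: 8 4-bromo-3-methoxyphenol
Product: 9 4-(benzyloxy)-1-bromo-2-methoxybenzene
Conditions: BnBr (1.1 equiv), K2CO3 (1.5 equiv), DMF, 60 °C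
Reagents that add atoms: benzyl bromide, BrCc1ccccc1
Why: Williamson ether synthesis (SN2 of the phenoxide on benzyl bromide) masks the acidic phenol before the organozinc step.

**Step 5**
Reactants: 7 3,5,7,8-tetramethoxy-4H-chromen-4-one; 9 4-(benzyloxy)-1-bromo-2-methoxybenzene
Product: 11 2-[4-(benzyloxy)-2-methoxyphenyl]-3,5,7,8-tetramethoxy-4H-chromen-4-one, via chromon-2-ylzinc chloride 10 (not isolated)
Conditions: TMPZnCl·LiCl (1.2 equiv), THF, 25 °C, 1 h; then 9 (1.1 equiv), Pd(OAc)2 (2 mol %), SPhos (4 mol %), THF, 50 °C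
Reagents that add atoms: none
Why: Deprotonative C–H zincation with the TMP-zinc amide takes the only acidic ring-C hydrogen (C2–H, activated by O1, the carbonyl and the 3-OMe; C3 is blocked, so no ring-opening β-elimination is possible and the carbonyl is not attacked), and the heteroarylzinc then undergoes Negishi coupling at zerovalent palladium (formed in situ from Pd(OAc)2) with the hindered electron-rich bromide, for which SPhos is suited.

**Step 6**
Reactants: 11 2-[4-(benzyloxy)-2-methoxyphenyl]-3,5,7,8-tetramethoxy-4H-chromen-4-one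
Product: 13 5,4'-dihydroxy-3,7,8,2'-tetramethoxyflavone, via aryloxydichloroborane 12 (not isolated)
Conditions: BCl3 (5 equiv), C6HMe5 (3 equiv), CH2Cl2, –78 °C, 1 h, then 0 °C, 2 h; then H2O
Reagents that add atoms: none
Why: Lewis-acid ether cleavage in two stages: BCl3 with pentamethylbenzene as benzyl-cation scavenger debenzylates at –78 °C, and on warming the six-membered boron chelate between the C4 carbonyl and the peri 5-OMe delivers chloride to that methyl only, so the 3-, 7-, 8- and 2'-OMe groups stay and no acid-induced ring opening (Wessely–Moser isomerisation) occurs.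

**Compound list**
1 | 1,2,3,5-tetramethoxybenzene | COc1cc(OC)c(OC)c(OC)c1 | starting material
2 | N,2-dimethoxy-N-methylacetamide | COCC(=O)N(C)OC | starting material
3 | (2,3,4,6-tetramethoxyphenyl)lithium | [Li]c1c(OC)cc(OC)c(OC)c1OC | intermediate
4 | 2-methoxy-1-(2,3,4,6-tetramethoxyphenyl)ethan-1-one | COCC(=O)c1c(OC)cc(OC)c(OC)c1OC | intermediate
5 | 1-(2-hydroxy-3,4,6-trimethoxyphenyl)-2-methoxyethan-1-one | COCC(=O)c1c(OC)cc(OC)c(OC)c1O | intermediate
6 | (Z)-3-(dimethylamino)-1-(2-hydroxy-3,4,6-trimethoxyphenyl)-2-methoxyprop-2-en-1-one (expected isomer; geometry is lost on ring closure) | CN(C)/C=C(\OC)C(=O)c1c(OC)cc(OC)c(OC)c1O | intermediate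
7 | 3,5,7,8-tetramethoxy-4H-chromen-4-one | COc1coc2c(OC)c(OC)cc(OC)c2c1=O | intermediate
8 | 4-bromo-3-methoxyphenol | COc1cc(O)ccc1Br | starting material
9 | 4-(benzyloxy)-1-bromo-2-methoxybenzene | COc1cc(OCc2ccccc2)ccc1Br | intermediate
10 | chloro(3,5,7,8-tetramethoxy-4-oxo-4H-chromen-2-yl)zinc (LiCl complex) | COc1c([Zn]Cl)oc2c(OC)c(OC)cc(OC)c2c1=O | intermediate
11 | 2-[4-(benzyloxy)-2-methoxyphenyl]-3,5,7,8-tetramethoxy-4H-chromen-4-one | COc1cc(OCc2ccccc2)ccc1-c1oc2c(OC)c(OC)cc(OC)c2c(=O)c1OC | intermediate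
12 | dichloro[3-methoxy-4-(3,5,7,8-tetramethoxy-4-oxo-4H-chromen-2-yl)phenoxy]borane | COc1cc(OB(Cl)Cl)ccc1-c1oc2c(OC)c(OC)cc(OC)c2c(=O)c1OC | intermediate
13 | 5,4'-dihydroxy-3,7,8,2'-tetramethoxyflavone [5-hydroxy-2-(4-hydroxy-2-methoxyphenyl)-3,7,8-trimethoxy-4H-chromen-4-one] | COc1cc(O)ccc1-c1oc2c(OC)c(OC)cc(O)c2c(=O)c1OC | target

**Summary**
Total steps: 6. Longest linear sequence: 5 (steps 1, 2, 3, 5, 6); step 4 is the ring B branch.

**Steps most likely to fail, each with a fallback**

Step 5 (C2–H zincation/Negishi coupling; the key step, untested on a 3-methoxychromone and forming a biaryl-type bond with one ortho substituent on each side). The fallback gives up C–H metalation and builds ring C around ring B in the classical way. It sets out from 9 and 5 and comes back at 11. Bromide 9 with Mg in THF gives [4-(benzyloxy)-2-methoxyphenyl]magnesium bromide F7, which is carboxylated with CO2 and acidified to 4-(benzyloxy)-2-methoxybenzoic acid F8. Steglich esterification of phenol 5 with F8 (EDC·HCl, DMAP, CH2Cl2) gives 3,5,6-trimethoxy-2-(methoxyacetyl)phenyl 4-(benzyloxy)-2-methoxybenzoate F9. Baker–Venkataraman rearrangement (KOH, pyridine, 50 °C) moves the aroyl group to carbon and gives 1-[4-(benzyloxy)-2-methoxyphenyl]-3-(2-hydroxy-3,4,6-trimethoxyphenyl)-2-methoxypropane-1,3-dione F10 (racemic, enolisable). Cyclodehydration (TsOH cat., toluene, 80 °C) then gives 11.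

Step 6 (one-pot double deprotection; risk of also cleaving the 3-OMe or 8-OMe, or of benzylating the electron-rich rings). The fallback separates the two cleavages into orthogonal reactions. It sets out from 11 and comes back at 13. Hydrogenolysis (H2, Pd/C, EtOAc/MeOH, rt) removes only the benzyl group and gives 2-(4-hydroxy-2-methoxyphenyl)-3,5,7,8-tetramethoxy-4H-chromen-4-one F11. The 5-OMe alone is then cleaved through its aluminium chelate (AlCl3, MeCN, rt to 50 °C, dilute HCl work-up) to give 13.

Step 2 (regioselective mono-demethylation in the presence of the ω-OMe, which can also chelate boron). The fallback installs the 3-oxygen after the chromone is made, so that the selective demethylation is the long-established AlCl3 one on the simple acetyl compound. It sets out from 1 and comes back at 7.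
- Friedel–Crafts acetylation of 1 (AcCl, AlCl3, Et2O, 0 °C → rt) passes through 1-(2,3,4,6-tetramethoxyphenyl)ethan-1-one F1, which loses its flanked ortho methyl group in the same pot to give 1-(2-hydroxy-3,4,6-trimethoxyphenyl)ethan-1-one F2.
- DMF-DMA (toluene, 100 °C) gives (E)-3-(dimethylamino)-1-(2-hydroxy-3,4,6-trimethoxyphenyl)prop-2-en-1-one F3, which closes in AcOH to 5,7,8-trimethoxy-4H-chromen-4-one F4.
- Epoxidation with dimethyldioxirane (acetone/CH2Cl2, 0 °C) gives 5,7,8-trimethoxychromone 2,3-epoxide F5 (racemic, cis-fused), and TsOH (cat.) isomerises it to 3-hydroxy-5,7,8-trimethoxy-4H-chromen-4-one F6.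
- O-Methylation (MeI, K2CO3, acetone, 56 °C) gives 7.

**Further compounds**
F1 | step 2 | 1-(2,3,4,6-tetramethoxyphenyl)ethan-1-one | CC(=O)c1c(OC)cc(OC)c(OC)c1OC
F2 | step 2 | 1-(2-hydroxy-3,4,6-trimethoxyphenyl)ethan-1-one | CC(=O)c1c(OC)cc(OC)c(OC)c1O
F3 | step 2 | (E)-3-(dimethylamino)-1-(2-hydroxy-3,4,6-trimethoxyphenyl)prop-2-en-1-one | CN(C)/C=C/C(=O)c1c(OC)cc(OC)c(OC)c1O
F4 | step 2 | 5,7,8-trimethoxy-4H-chromen-4-one | COc1cc(OC)c2c(=O)ccoc2c1OC
F5 | step 2 | 5,7,8-trimethoxychromone 2,3-epoxide (racemic, cis-fused; one enantiomer drawn) | COc1cc(OC)c2C(=O)[C@@H]3O[C@@H]3Oc2c1OC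
F6 | step 2 | 3-hydroxy-5,7,8-trimethoxy-4H-chromen-4-one | COc1cc(OC)c2c(=O)c(O)coc2c1OC
F7 | step 5 | [4-(benzyloxy)-2-methoxyphenyl]magnesium bromide | COc1cc(OCc2ccccc2)ccc1[Mg]Br
F8 | step 5 | 4-(benzyloxy)-2-methoxybenzoic acid | COc1cc(OCc2ccccc2)ccc1C(=O)O
F9 | step 5 | 3,5,6-trimethoxy-2-(methoxyacetyl)phenyl 4-(benzyloxy)-2-methoxybenzoate | COCC(=O)c1c(OC)cc(OC)c(OC)c1OC(=O)c1ccc(OCc2ccccc2)cc1OC
F10 | step 5 | 1-[4-(benzyloxy)-2-methoxyphenyl]-3-(2-hydroxy-3,4,6-trimethoxyphenyl)-2-methoxypropane-1,3-dione (racemic, enolisable) | COC(C(=O)c1ccc(OCc2ccccc2)cc1OC)C(=O)c1c(OC)cc(OC)c(OC)c1O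
F11 | step 6 | 2-(4-hydroxy-2-methoxyphenyl)-3,5,7,8-tetramethoxy-4H-chromen-4-one | COc1cc(O)ccc1-c1oc2c(OC)c(OC)cc(OC)c2c(=O)c1OC
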